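## Retrosynthetic overview

Eudesmane locants are used in the text: C10 is the quaternary carbon with the methyl group, C5 the ring-fusion CH, C3=C4 the ring-A alkene, C15 the CH2O carbon, C7 the ring-B CH carrying the acrylic acid C11(=C13H2)–C12O2H, and C8/C9 the two ring-B CH2 groups between C7 and C10.

1. The cis-coumarate goes on last: Z-selective Horner–Wadsworth–Emmons olefination of 4-tert-butoxybenzaldehyde with the C15 phosphonoacetate, then one acidolysis frees the acid and the phenol.
2. Ring B is disconnected at C7–C8: a primary C8 radical, made from a vinyl group on C10 by hydroboration, closes 6-exo onto C7 of a 2-(sulfonylmethyl)-2-enoate and expels the sulfonyl radical.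
3. The enabling feature is the exocyclic allyl unit C7–C11(=C13H2)–CO2H on ring B: attack at C7 with loss of a leaving group from C13 (SH2') delivers exactly this acrylate, and the C8–C9 bridge to C10 is a masked vinyl group.
4. The monocyclic precursor (ring A) comes from an enantioselective Diels–Alder reaction (sets C10), a Stille coupling (C15), a reagent-controlled ketone reduction and a Johnson–Claisen rearrangement that carries the C3 carbinol centre over to C5 and leaves the C3=C4 alkene.
5. Order of ring formation: ring A (step 2, cycloaddition), then ring B (step 13, radical cyclization).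

Key step: step 13

Remark: the (S)-configured oxazaborolidinium catalyst is written for step 2 on the basis of the formyl C–H···O binding model for 2-substituted acroleins; the sense of induction is to be confirmed at enone 6, and the mirror-image catalyst would serve if the opposite sense were found.

## Route

Step 1
Reactants: 1 but-3-en-2-one
Product: 2 2-[(triisopropylsilyl)oxy]buta-1,3-diene
Conditions: i-Pr3SiOTf, Et3N, CH2Cl2, 0 °C → rt
Reagents that add atoms: triisopropylsilyl trifluoromethanesulfonate, CC(C)[Si](OS(=O)(=O)C(F)(F)F)(C(C)C)C(C)C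
Why: Soft enolisation (O-silylation of the enone by a silyl triflate/amine pair) gives the cross-conjugated 2-siloxydiene, the bulky silyl group being chosen so that the enol ether survives the acidic catalyst of step 2; no stereocentre is formed.

Step 2
Reactants: 2 2-[(triisopropylsilyl)oxy]buta-1,3-diene; 3 2-methylprop-2-enal
Product: 4 (1S)-1-methyl-4-[(triisopropylsilyl)oxy]cyclohex-3-ene-1-carbaldehyde
Conditions: (S)-3,3-diphenyl-1-(2-methylphenyl)tetrahydro-1H,3H-pyrrolo[1,2-c][1,3,2]oxazaborole·HN(SO2CF3)2 (20 mol %), CH2Cl2, −78 → −40 °C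
Reagents that add atoms: none
Why: Enantioselective Diels–Alder reaction under chiral oxazaborolidinium catalysis: the 2-siloxy group enforces the "para" orientation, and the boron-bound s-trans enal is shielded on one face by an aryl group of the catalyst, so the diene adds to the open face and the quaternary carbon (later C10) should be set as S.

Step 3
Reactants: 4 (1S)-1-methyl-4-[(triisopropylsilyl)oxy]cyclohex-3-ene-1-carbaldehyde
Product: 5 {[(4S)-4-ethenyl-4-methylcyclohex-1-en-1-yl]oxy}triisopropylsilane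
Conditions: Ph3PCH3Br, KOtBu, THF, 0 °C → rt
Reagents that add atoms: methyltriphenylphosphonium bromide, C[P+](c1ccccc1)(c1ccccc1)c1ccccc1.[Br-]
Why: Wittig methylenation of a non-enolisable neopentyl aldehyde turns the formyl group into the vinyl group that later supplies C9 and C8; the silyl enol ether and the quaternary centre are untouched.

Step 4
Reactants: 5 {[(4S)-4-ethenyl-4-methylcyclohex-1-en-1-yl]oxy}triisopropylsilane
Product: 6 (4R)-4-ethenyl-4-methylcyclohex-2-en-1-one
Conditions: Pd(OAc)2 (10 mol %), O2 (1 atm), DMSO, 60 °C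
Reagents that add atoms: none
Why: Saegusa–Ito oxidation: the regiodefined silyl enol ether gives a palladium enolate whose only β-hydrogens are at C5, so β-hydride elimination should yield the 4,4-disubstituted enone (the descriptor changes from S to R by priority rules only).

Step 5
Reactants: 6 (4R)-4-ethenyl-4-methylcyclohex-2-en-1-one
Product: 7 (4R)-4-ethenyl-2-iodo-4-methylcyclohex-2-en-1-one
Conditions: I2, pyridine, CH2Cl2, 0 °C → rt
Reagents that add atoms: iodine, II
Why: α-Iodination of the enone by the conjugate addition–iodination–elimination sequence with pyridine, a reaction type well established for 4,4-disubstituted cyclohexenones, places a coupling handle on C4.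

Step 6
Reactants: 7 (4R)-4-ethenyl-2-iodo-4-methylcyclohex-2-en-1-one
Product: 8 (4R)-4-ethenyl-2-(hydroxymethyl)-4-methylcyclohex-2-en-1-one
Conditions: Bu3SnCH2OH, Pd(PPh3)4 (5 mol %), 1,4-dioxane, 90 °C
Reagents that add atoms: (tributylstannyl)methanol, OC[Sn](CCCC)(CCCC)CCCC
Why: Stille cross-coupling: oxidative addition of the α-iodoenone, transfer of the hydroxymethyl group from tin and reductive elimination install C15 as a primary alcohol.

Step 7
Reactants: 8 (4R)-4-ethenyl-2-(hydroxymethyl)-4-methylcyclohex-2-en-1-one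
Product: 9 (4R)-2-({[tert-butyl(dimethyl)silyl]oxy}methyl)-4-ethenyl-4-methylcyclohex-2-en-1-one
Conditions: TBSCl, imidazole, CH2Cl2, 0 °C → rt
Reagents that add atoms: tert-butyl(chloro)dimethylsilane, CC(C)(C)[Si](C)(C)Cl
Why: Imidazole-assisted silylation of the primary alcohol protects C15–OH through the reductions and the radical step.

Step 8
Reactants: 9 (4R)-2-({[tert-butyl(dimethyl)silyl]oxy}methyl)-4-ethenyl-4-methylcyclohex-2-en-1-one
Product: 10 (1S,4R)-2-({[tert-butyl(dimethyl)silyl]oxy}methyl)-4-ethenyl-4-methylcyclohex-2-en-1-ol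
Conditions: (R)-1-methyl-3,3-diphenyltetrahydro-1H,3H-pyrrolo[1,2-c][1,3,2]oxazaborole (20 mol %), catecholborane, toluene, −78 °C
Reagents that add atoms: none
Why: Corey–Bakshi–Shibata reduction: reagent-controlled 1,2-hydride delivery with the substituted alkenyl carbon as the large group should give, with the (R)-catalyst, the (S)-carbinol, that is the hydroxyl cis to the C10 methyl group, while catecholborane at −78 °C leaves the vinyl group alone.

Step 9
Reactants: 10 (1S,4R)-2-({[tert-butyl(dimethyl)silyl]oxy}methyl)-4-ethenyl-4-methylcyclohex-2-en-1-ol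
Product: 12 ethyl 2-[(1R,6R)-2-({[tert-butyl(dimethyl)silyl]oxy}methyl)-6-ethenyl-6-methylcyclohex-2-en-1-yl]acetate, via ketene acetal 11 (not isolated)
Conditions: MeC(OEt)3, EtCO2H (cat.), xylenes, 140 °C, EtOH distilled off
Reagents that add atoms: triethyl orthoacetate, CC(OCC)(OCC)OCC
Why: Johnson–Claisen rearrangement: the ketene acetal formed at the allylic oxygen undergoes a suprafacial [3,3]-sigmatropic shift, so the C3–O stereocentre is exchanged for the C5–C6 bond on the same ring face (cis to the C10 methyl, trans to the vinyl group) and the alkene moves to C3=C4.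

Step 10
Reactants: 12 ethyl 2-[(1R,6R)-2-({[tert-butyl(dimethyl)silyl]oxy}methyl)-6-ethenyl-6-methylcyclohex-2-en-1-yl]acetate
Product: 13 2-[(1R,6R)-2-({[tert-butyl(dimethyl)silyl]oxy}methyl)-6-ethenyl-6-methylcyclohex-2-en-1-yl]acetaldehyde
Conditions: i-Bu2AlH, CH2Cl2, −78 °C; aq. KNaC4H4O6
Reagents that add atoms: none
Why: Partial reduction of the ethyl ester with i-Bu2AlH at −78 °C stops at the tetrahedral aluminium hemiacetal, which gives the aldehyde (C7) on work-up; no stereocentre is touched.

Step 11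
Reactants: 13 2-[(1R,6R)-2-({[tert-butyl(dimethyl)silyl]oxy}methyl)-6-ethenyl-6-methylcyclohex-2-en-1-yl]acetaldehyde; 14 tert-butyl prop-2-enoate
Product: 15 tert-butyl 4-[(1R,6R)-2-({[tert-butyl(dimethyl)silyl]oxy}methyl)-6-ethenyl-6-methylcyclohex-2-en-1-yl]-3-hydroxy-2-methylidenebutanoate (both carbinol epimers)
Conditions: 1,4-diazabicyclo[2.2.2]octane (1 equiv), MeOH (minimum volume), rt, several days
Reagents that add atoms: none
Why: Morita–Baylis–Hillman reaction: the amine adds to the acrylate, the zwitterionic enolate adds to the aldehyde and the amine is eliminated; the new carbinol centre forms without control, which does not matter because step 12 removes it.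

Step 12
Reactants: 15 tert-butyl 4-[(1R,6R)-2-({[tert-butyl(dimethyl)silyl]oxy}methyl)-6-ethenyl-6-methylcyclohex-2-en-1-yl]-3-hydroxy-2-methylidenebutanoate
Product: 17 tert-butyl (2Z)-2-[(benzenesulfonyl)methyl]-4-[(1R,6R)-2-({[tert-butyl(dimethyl)silyl]oxy}methyl)-6-ethenyl-6-methylcyclohex-2-en-1-yl]but-2-enoate, via allylic acetate 16 (not isolated)
Conditions: Ac2O, Et3N, 4-(dimethylamino)pyridine (cat.), DMF, 0 °C; then PhSO2Na, rt
Reagents that add atoms: sodium benzenesulfinate, [Na+].[O-]S(=O)c1ccccc1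
Why: Acetylation followed by SN2' displacement of the allylic acetate by the sulfur of the sulfinate gives the conjugated trisubstituted allyl sulfone (Z expected, the geometry being irrelevant for step 13) and erases the carbinol centre.

Step 13
Reactants: 17 tert-butyl (2Z)-2-[(benzenesulfonyl)methyl]-4-[(1R,6R)-2-({[tert-butyl(dimethyl)silyl]oxy}methyl)-6-ethenyl-6-methylcyclohex-2-en-1-yl]but-2-enoate
Product: 19 tert-butyl 2-[(2R,4aR,8aR)-8-({[tert-butyl(dimethyl)silyl]oxy}methyl)-4a-methyl-1,2,3,4,4a,5,6,8a-octahydronaphthalen-2-yl]prop-2-enoate, via B-alkylcatecholborane 18 (not isolated)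
Conditions: catecholborane (2 equiv), N,N-dimethylacetamide (20 mol %), CH2Cl2, 40 °C; MeOH (quench of excess borane); then CH2Cl2 (0.01 M), air (slow admission), 40 °C
Reagents that add atoms: none
Why: Proposed new method: anti-Markovnikov hydroboration of the only monosubstituted alkene gives B-alkylcatecholborane 18; homolytic substitution at boron releases the primary C8 radical, which adds 6-exo-trig to C7 (the β-carbon of the unsaturated ester), and the resulting tertiary α-ester radical expels PhSO2•, which attacks boron of the next molecule of 18 and carries the chain. The closest known reactions are the intermolecular radical allylation of B-alkylcatecholboranes with 2-(sulfonylmethyl)acrylates and 6-exo cyclizations of alkyl radicals onto enoates that end by β-elimination; the new element is their union in one ring closure. Ring B closes in the 6-exo-trig mode through a chair transition state fused trans to ring A, because the two reacting chains on C5 and C10 are trans and both equatorial. The new stereocentre C7 is set by that chair: the alkenyl branch lies pseudo-equatorial to avoid the axial hydrogens at C5 and C9, which places the acrylate cis to the angular methyl group. The step needs chemoselective hydroboration (secured by the steric gap between a vinyl group and two trisubstituted alkenes), attack at C7 rather than on the C3=C4 alkene or 1,5-hydrogen transfer from C6 (secured by the polarity match of a nucleophilic alkyl radical with the doubly activated acceptor and by the strain of the bridged alternatives), and high dilution against intermolecular allylation. In one operation ring B, the C7 stereocentre and the exocyclic methylene of the acrylate are formed and the sulfone is removed.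

Step 14
Reactants: 19 tert-butyl 2-[(2R,4aR,8aR)-8-({[tert-butyl(dimethyl)silyl]oxy}methyl)-4a-methyl-1,2,3,4,4a,5,6,8a-octahydronaphthalen-2-yl]prop-2-enoate
Product: 20 tert-butyl 2-[(2R,4aR,8aR)-8-(hydroxymethyl)-4a-methyl-1,2,3,4,4a,5,6,8a-octahydronaphthalen-2-yl]prop-2-enoate
Conditions: HF·pyridine, THF, 0 °C → rt
Reagents that add atoms: none
Why: Fluoride-mediated cleavage of the silyl ether (strong Si–F bond) frees the primary allylic alcohol under conditions that leave the tert-butyl ester and the acrylate intact.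

Step 15
Reactants: 20 tert-butyl 2-[(2R,4aR,8aR)-8-(hydroxymethyl)-4a-methyl-1,2,3,4,4a,5,6,8a-octahydronaphthalen-2-yl]prop-2-enoate; 21 2-(diphenoxyphosphoryl)acetic acid
Product: 22 tert-butyl 2-[(2R,4aR,8aR)-8-({[2-(diphenoxyphosphoryl)acetyl]oxy}methyl)-4a-methyl-1,2,3,4,4a,5,6,8a-octahydronaphthalen-2-yl]prop-2-enoate
Conditions: N,N'-dicyclohexylcarbodiimide, 4-(dimethylamino)pyridine (cat.), CH2Cl2, 0 °C → rt
Reagents that add atoms: none
Why: Carbodiimide-mediated (Steglich-type) esterification of the unhindered primary allylic alcohol with the phosphonoacetic acid.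

Step 16
Reactants: 22 tert-butyl 2-[(2R,4aR,8aR)-8-({[2-(diphenoxyphosphoryl)acetyl]oxy}methyl)-4a-methyl-1,2,3,4,4a,5,6,8a-octahydronaphthalen-2-yl]prop-2-enoate; 23 4-tert-butoxybenzaldehyde
Product: 24 tert-butyl 2-[(2R,4aR,8aR)-8-({[(2Z)-3-(4-tert-butoxyphenyl)prop-2-enoyl]oxy}methyl)-4a-methyl-1,2,3,4,4a,5,6,8a-octahydronaphthalen-2-yl]prop-2-enoate
Conditions: KN(SiMe3)2 (1.0 equiv), 18-crown-6, THF, −78 °C; then 23, −78 → −40 °C, dark
Reagents that add atoms: none
Why: Z-selective Horner–Wadsworth–Emmons olefination of the Ando type: with aryloxy groups on phosphorus the syn-oxaphosphetane collapses faster than it equilibrates, which should give the cis-cinnamate, and one equivalent of base at −78 °C keeps the phosphonate anion from the acrylate.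

Step 17
Reactants: 24 tert-butyl 2-[(2R,4aR,8aR)-8-({[(2Z)-3-(4-tert-butoxyphenyl)prop-2-enoyl]oxy}methyl)-4a-methyl-1,2,3,4,4a,5,6,8a-octahydronaphthalen-2-yl]prop-2-enoate
Product: 25 2-[(2R,4aR,8aR)-8-({[(2Z)-3-(4-hydroxyphenyl)prop-2-enoyl]oxy}methyl)-4a-methyl-1,2,3,4,4a,5,6,8a-octahydronaphthalen-2-yl]prop-2-enoic acid (CNP0183482.1)
Conditions: CF3CO2H/CH2Cl2 (1:4), anisole, 0 °C → rt, dark
Reagents that add atoms: none
Why: Acidolysis (E1 loss of the tert-butyl cation as 2-methylpropene) unmasks the carboxylic acid and the phenol in one operation, while cold, brief, dark conditions should keep the Z-alkene and the allylic ester intact.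

## Compound list

1 | but-3-en-2-one | CC(=O)C=C | starting material
2 | 2-[(triisopropylsilyl)oxy]buta-1,3-diene | C=CC(=C)O[Si](C(C)C)(C(C)C)C(C)C | intermediate
3 | 2-methylprop-2-enal (methacrolein) | C=C(C)C=O | starting material
4 | (1S)-1-methyl-4-[(triisopropylsilyl)oxy]cyclohex-3-ene-1-carbaldehyde | O=C[C@@]1(C)CCC(O[Si](C(C)C)(C(C)C)C(C)C)=CC1 | intermediate
5 | {[(4S)-4-ethenyl-4-methylcyclohex-1-en-1-yl]oxy}triisopropylsilane | C=C[C@@]1(C)CCC(O[Si](C(C)C)(C(C)C)C(C)C)=CC1 | intermediate
6 | (4R)-4-ethenyl-4-methylcyclohex-2-en-1-one | C=C[C@@]1(C)CCC(=O)C=C1 | intermediate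
7 | (4R)-4-ethenyl-2-iodo-4-methylcyclohex-2-en-1-one | C=C[C@@]1(C)CCC(=O)C(I)=C1 | intermediate
8 | (4R)-4-ethenyl-2-(hydroxymethyl)-4-methylcyclohex-2-en-1-one | C=C[C@@]1(C)CCC(=O)C(CO)=C1 | intermediate
9 | (4R)-2-({[tert-butyl(dimethyl)silyl]oxy}methyl)-4-ethenyl-4-methylcyclohex-2-en-1-one | C=C[C@@]1(C)CCC(=O)C(CO[Si](C)(C)C(C)(C)C)=C1 | intermediate
10 | (1S,4R)-2-({[tert-butyl(dimethyl)silyl]oxy}methyl)-4-ethenyl-4-methylcyclohex-2-en-1-ol (hydroxyl cis to the ring methyl) | C=C[C@@]1(C)CC[C@H](O)C(CO[Si](C)(C)C(C)(C)C)=C1 | intermediate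
11 | ketene acetal: tert-butyl{[(3R,6S)-6-[(1-ethoxyethenyl)oxy]-3-ethenyl-3-methylcyclohex-1-en-1-yl]methoxy}dimethylsilane (same spatial arrangement as 10) | C=C[C@@]1(C)CC[C@H](OC(=C)OCC)C(CO[Si](C)(C)C(C)(C)C)=C1 | intermediate (not isolated)
12 | ethyl 2-[(1R,6R)-2-({[tert-butyl(dimethyl)silyl]oxy}methyl)-6-ethenyl-6-methylcyclohex-2-en-1-yl]acetate (side chain cis to the ring methyl) | C=C[C@@]1(C)CCC=C(CO[Si](C)(C)C(C)(C)C)[C@@H]1CC(=O)OCC | intermediate
13 | 2-[(1R,6R)-2-({[tert-butyl(dimethyl)silyl]oxy}methyl)-6-ethenyl-6-methylcyclohex-2-en-1-yl]acetaldehyde | C=C[C@@]1(C)CCC=C(CO[Si](C)(C)C(C)(C)C)[C@@H]1CC=O | intermediate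
14 | tert-butyl prop-2-enoate | C=CC(=O)OC(C)(C)C | starting material
15 | tert-butyl 4-[(1R,6R)-2-({[tert-butyl(dimethyl)silyl]oxy}methyl)-6-ethenyl-6-methylcyclohex-2-en-1-yl]-3-hydroxy-2-methylidenebutanoate (both carbinol epimers) | C=C[C@@]1(C)CCC=C(CO[Si](C)(C)C(C)(C)C)[C@@H]1CC(O)C(=C)C(=O)OC(C)(C)C | intermediate
16 | tert-butyl 3-(acetyloxy)-4-[(1R,6R)-2-({[tert-butyl(dimethyl)silyl]oxy}methyl)-6-ethenyl-6-methylcyclohex-2-en-1-yl]-2-methylidenebutanoate | C=C[C@@]1(C)CCC=C(CO[Si](C)(C)C(C)(C)C)[C@@H]1CC(OC(C)=O)C(=C)C(=O)OC(C)(C)C | intermediate (not isolated)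
17 | tert-butyl (2Z)-2-[(benzenesulfonyl)methyl]-4-[(1R,6R)-2-({[tert-butyl(dimethyl)silyl]oxy}methyl)-6-ethenyl-6-methylcyclohex-2-en-1-yl]but-2-enoate | C=C[C@@]1(C)CCC=C(CO[Si](C)(C)C(C)(C)C)[C@@H]1C/C=C(\CS(=O)(=O)c1ccccc1)C(=O)OC(C)(C)C | intermediate
18 | tert-butyl (2Z)-4-[(1R,6S)-6-[2-(1,3,2-benzodioxaborol-2-yl)ethyl]-2-({[tert-butyl(dimethyl)silyl]oxy}methyl)-6-methylcyclohex-2-en-1-yl]-2-[(benzenesulfonyl)methyl]but-2-enoate (same spatial arrangement as 17) | O1c2ccccc2OB1CC[C@@]1(C)CCC=C(CO[Si](C)(C)C(C)(C)C)[C@@H]1C/C=C(\CS(=O)(=O)c1ccccc1)C(=O)OC(C)(C)C | intermediate (not isolated)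
19 | tert-butyl 2-[(2R,4aR,8aR)-8-({[tert-butyl(dimethyl)silyl]oxy}methyl)-4a-methyl-1,2,3,4,4a,5,6,8a-octahydronaphthalen-2-yl]prop-2-enoate (trans ring fusion, acrylate cis to the angular methyl) | C=C(C(=O)OC(C)(C)C)[C@@H]1CC[C@@]2(C)CCC=C(CO[Si](C)(C)C(C)(C)C)[C@@H]2C1 | intermediate
20 | tert-butyl 2-[(2R,4aR,8aR)-8-(hydroxymethyl)-4a-methyl-1,2,3,4,4a,5,6,8a-octahydronaphthalen-2-yl]prop-2-enoate | C=C(C(=O)OC(C)(C)C)[C@@H]1CC[C@@]2(C)CCC=C(CO)[C@@H]2C1 | intermediate
21 | 2-(diphenoxyphosphoryl)acetic acid | OC(=O)CP(=O)(Oc1ccccc1)Oc1ccccc1 | starting material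
22 | tert-butyl 2-[(2R,4aR,8aR)-8-({[2-(diphenoxyphosphoryl)acetyl]oxy}methyl)-4a-methyl-1,2,3,4,4a,5,6,8a-octahydronaphthalen-2-yl]prop-2-enoate | C=C(C(=O)OC(C)(C)C)[C@@H]1CC[C@@]2(C)CCC=C(COC(=O)CP(=O)(Oc3ccccc3)Oc3ccccc3)[C@@H]2C1 | intermediate
23 | 4-tert-butoxybenzaldehyde | CC(C)(C)Oc1ccc(C=O)cc1 | starting material
24 | tert-butyl 2-[(2R,4aR,8aR)-8-({[(2Z)-3-(4-tert-butoxyphenyl)prop-2-enoyl]oxy}methyl)-4a-methyl-1,2,3,4,4a,5,6,8a-octahydronaphthalen-2-yl]prop-2-enoate | C=C(C(=O)OC(C)(C)C)[C@@H]1CC[C@@]2(C)CCC=C(COC(=O)/C=C\c3ccc(OC(C)(C)C)cc3)[C@@H]2C1 | intermediate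
25 | 2-[(2R,4aR,8aR)-8-({[(2Z)-3-(4-hydroxyphenyl)prop-2-enoyl]oxy}methyl)-4a-methyl-1,2,3,4,4a,5,6,8a-octahydronaphthalen-2-yl]prop-2-enoic acid | C=C(C(=O)O)[C@@H]1CC[C@@]2(C)CCC=C(COC(=O)/C=C\c3ccc(O)cc3)[C@@H]2C1 | target

## Step count and risks

Total step count: 17. Longest linear sequence: 17 steps (from but-3-en-2-one).

Steps most likely to fail:

1. Step 13 (key step, proposed new method). The boron-centred chain may fail to propagate at the dilution the ring closure needs, catecholborane may reduce the enoate conjugatively, or the C8 radical may be lost by 1,5-hydrogen transfer from C6 or by attack on the ring-A alkene. The fallback uses known chemistry and sets out from 17. Hydroboration with 9-borabicyclo[3.3.1]nonane (THF, 0 °C → rt) gives the B-alkyl-9-borabicyclo[3.3.1]nonane F1, which is oxidised in the same flask (NaBO3·4H2O) to the primary alcohol F2. Iodination (I2, PPh3, imidazole, CH2Cl2) gives the primary iodide F3. Irradiation of F3 with (Bu3Sn)2 in benzene at 80 °C and 0.005 M then effects iodine abstraction by Bu3Sn•, 6-exo cyclization and loss of PhSO2•, which regenerates Bu3Sn• from the ditin. The route is rejoined at 19.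

2. Step 11. Addition of the amine–acrylate zwitterion to a β-branched, enolisable aldehyde may be so slow that self-aldol condensation of 13 overtakes product formation. The fallback sets out from 13: tert-butyl propiolate is hydroaluminated (i-Bu2AlH, N-methylmorpholine N-oxide, THF, 0 °C) to the vinylalane tert-butyl 2-(diisobutylalumanyl)prop-2-enoate F4, which should add to 13 within hours at 0 °C. The route is rejoined at 15.

3. Step 17. The acid may promote Z→E isomerisation of the electron-rich cinnamate, ionisation of the allylic ester, or tert-butylation of the phenol. The fallback sets out from 20 and applies acid only to the robust E-isomer. Mitsunobu esterification with trans-4-hydroxycinnamic acid (PPh3, diisopropyl azodicarboxylate, THF, 0 °C; the carboxylic acid should react in preference to the phenol) gives the E-configured ester F5. CF3CO2H/CH2Cl2 removes the tert-butyl ester to give the E-isomer of the target F6. Irradiation (365 nm, MeCN, or visible light with a triplet sensitiser) should move the alkene to a Z-rich photostationary mixture, from which 25 is separated by chromatography in the dark while F6 is recycled. The route is rejoined at 25.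

## Further compounds

F1 | step 13 | tert-butyl (2Z)-2-[(benzenesulfonyl)methyl]-4-[(1R,6S)-6-[2-(9-borabicyclo[3.3.1]nonan-9-yl)ethyl]-2-({[tert-butyl(dimethyl)silyl]oxy}methyl)-6-methylcyclohex-2-en-1-yl]but-2-enoate | C1CC2CCCC(C1)B2CC[C@@]1(C)CCC=C(CO[Si](C)(C)C(C)(C)C)[C@@H]1C/C=C(\CS(=O)(=O)c1ccccc1)C(=O)OC(C)(C)C
F2 | step 13 | tert-butyl (2Z)-2-[(benzenesulfonyl)methyl]-4-[(1R,6R)-2-({[tert-butyl(dimethyl)silyl]oxy}methyl)-6-(2-hydroxyethyl)-6-methylcyclohex-2-en-1-yl]but-2-enoate | OCC[C@@]1(C)CCC=C(CO[Si](C)(C)C(C)(C)C)[C@@H]1C/C=C(\CS(=O)(=O)c1ccccc1)C(=O)OC(C)(C)C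
F3 | step 13 | tert-butyl (2Z)-2-[(benzenesulfonyl)methyl]-4-[(1R,6R)-2-({[tert-butyl(dimethyl)silyl]oxy}methyl)-6-(2-iodoethyl)-6-methylcyclohex-2-en-1-yl]but-2-enoate | ICC[C@@]1(C)CCC=C(CO[Si](C)(C)C(C)(C)C)[C@@H]1C/C=C(\CS(=O)(=O)c1ccccc1)C(=O)OC(C)(C)C
F4 | step 11 | tert-butyl 2-(diisobutylalumanyl)prop-2-enoate | C=C([Al](CC(C)C)CC(C)C)C(=O)OC(C)(C)C
F5 | step 17 | tert-butyl 2-[(2R,4aR,8aR)-8-({[(2E)-3-(4-hydroxyphenyl)prop-2-enoyl]oxy}methyl)-4a-methyl-1,2,3,4,4a,5,6,8a-octahydronaphthalen-2-yl]prop-2-enoate | C=C(C(=O)OC(C)(C)C)[C@@H]1CC[C@@]2(C)CCC=C(COC(=O)/C=C/c3ccc(O)cc3)[C@@H]2C1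
F6 | step 17 | 2-[(2R,4aR,8aR)-8-({[(2E)-3-(4-hydroxyphenyl)prop-2-enoyl]oxy}methyl)-4a-methyl-1,2,3,4,4a,5,6,8a-octahydronaphthalen-2-yl]prop-2-enoic acid | C=C(C(=O)O)[C@@H]1CC[C@@]2(C)CCC=C(COC(=O)/C=C/c3ccc(O)cc3)[C@@H]2C1
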